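**Retrosynthetic overview**

1. Isochromene numbering is used (ring A = pyran C1, O2, C3, C4, C4a, C8a; ring B = carbocycle C4a, C5–C8, C8a). The target comes from its tris-silylated form by fluoride, and that from acylation of the C8 hydroxyl of a cis-7,8-diol with silyl-protected orsellinoyl chloride.
2. The cis-diol comes from closure of ring B at C7–C8: an intramolecular aldol addition of an acyloin–aldehyde under a chiral dinuclear zinc catalyst, which makes the bond, the ring and both stereocentres (7R,8R) in one operation from a precursor with no fixed stereocentre.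
3. The acyloin–aldehyde comes from carbonylation of a C8a enol triflate (C8) and from a sulfide contraction between a pyran-4-thione and a bromoketone made from acetoin (C4a=C5, C6, C7, methyl).
4. Ring A is bought whole as kojic acid (5-OH becomes the triflate, CH2OH becomes the acrylate), so the ring order is A (purchased), then B (key step).
5. Enabling feature: ring B holds O=C6–C7(OH)(CH3)–C8H(O), an acyloin-aldol retron. C7 has no hydrogen and C8a is sp2, so the adduct cannot dehydrate toward a benzopyrylium. C6 is a vinylogous ester through C5=C4a and O2 of ring A, so C7 is the only enolisable carbon.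

Key step: step 10

Remark: racemic acetoin is used, so every intermediate carrying the CH(OR)CH3 unit is racemic at the future C7; that centre is planarised in the key step.
Remark: the enantiomer of the ProPhenol ligand is chosen so that (7R,8R) is formed.
Remark: the exocyclic C4a=C5 bond of the open precursors is a push–pull alkene expected to interconvert between E and Z; its SMILES are written without geometry.

**Route**

Step 1
Reactants: 1 kojic acid; 2 N-phenylbis(trifluoromethanesulfonimide)
Product: 3 6-(hydroxymethyl)-4-oxo-4H-pyran-3-yl trifluoromethanesulfonate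
Conditions: Et3N, DMF/CH2Cl2, 0 °C to rt
Reagents that add atoms: N-phenylbis(trifluoromethanesulfonimide) (2), FC(F)(F)S(=O)(=O)N(c1ccccc1)S(=O)(=O)C(F)(F)F
Why: Chemoselective phenol-type O-triflation: Et3N ionises only the acidic enolic 5-hydroxyl and the mild triflyl donor does not sulfonylate the neutral primary alcohol, which installs the future C8a handle.

Step 2
Reactants: 3 6-(hydroxymethyl)-4-oxo-4H-pyran-3-yl trifluoromethanesulfonate
Product: 4 6-formyl-4-oxo-4H-pyran-3-yl trifluoromethanesulfonate
Conditions: activated MnO2, CHCl3, rt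
Reagents that add atoms: none
Why: MnO2 oxidation of an allylic-type primary alcohol (conjugated with the pyranone C=C) should stop at the aldehyde and leave the enol triflate intact.

Step 3
Reactants: 4 6-formyl-4-oxo-4H-pyran-3-yl trifluoromethanesulfonate; 5 (triphenylphosphoranylidene)ketene; 6 2-(trimethylsilyl)ethanol
Product: 8 2-(trimethylsilyl)ethyl (E)-3-[4-oxo-5-(trifluoromethylsulfonyloxy)-4H-pyran-2-yl]prop-2-enoate, via ester ylide 7 (not isolated)
Conditions: 5 and 6, toluene, 80 °C; then 4, rt to 50 °C
Reagents that add atoms: (triphenylphosphoranylidene)ketene (5), O=C=C=P(c1ccccc1)(c1ccccc1)c1ccccc1; 2-(trimethylsilyl)ethanol (6), C[Si](C)(C)CCO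
Why: The alcohol adds to the cumulated ylide to give the stabilised ester ylide 7, whose Wittig reaction with the aldehyde should give the E-acrylate (the C3 side chain) as a fluoride-labile ester.

Step 4
Reactants: 8 2-(trimethylsilyl)ethyl (E)-3-[4-oxo-5-(trifluoromethylsulfonyloxy)-4H-pyran-2-yl]prop-2-enoate; 9 Lawesson's reagent
Product: 10 2-(trimethylsilyl)ethyl (E)-3-[4-thioxo-5-(trifluoromethylsulfonyloxy)-4H-pyran-2-yl]prop-2-enoate
Conditions: toluene, 70 °C
Reagents that add atoms: Lawesson's reagent (9), COc1ccc(cc1)P1(=S)SP(=S)(S1)c1ccc(OC)cc1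
Why: Thionation with Lawesson's reagent is fastest at the electron-rich vinylogous-ester carbonyl of a 4-pyranone, so the acrylate ester and the triflate should survive and the future C4a is activated for olefination.

Step 5
Reactants: 11 3-hydroxybutan-2-one (acetoin, racemic); 12 chlorotriethylsilane
Product: 13 3-(triethylsilyloxy)butan-2-one
Conditions: imidazole, DMF, 0 °C to rt
Reagents that add atoms: chlorotriethylsilane (12), CC[Si](Cl)(CC)CC
Why: Standard silylation of the secondary alcohol protects the acyloin oxygen (future O7) so that the ketone can be enolised regioselectively in the next step.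

Step 6
Reactants: 13 3-(triethylsilyloxy)butan-2-one; 14 chlorotrimethylsilane; 15 N-bromosuccinimide
Product: 17 1-bromo-3-(triethylsilyloxy)butan-2-one, via silyl enol ether 16 (not isolated)
Conditions: LiN(iPr)2 (LDA), TMSCl, THF, −78 °C; then NBS, NaHCO3, THF, −78 to 0 °C
Reagents that add atoms: N-bromosuccinimide (15), BrN1C(=O)CCC1=O; chlorotrimethylsilane (14), C[Si](C)(C)Cl, adds silicon to intermediate 16 only
Why: Kinetic deprotonation with in situ silyl trapping takes the unhindered methyl side of the α-silyloxy ketone, and electrophilic bromination of silyl enol ether 16 gives the bromomethyl ketone without touching the oxygenated carbon.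

Step 7
Reactants: 10 2-(trimethylsilyl)ethyl (E)-3-[4-thioxo-5-(trifluoromethylsulfonyloxy)-4H-pyran-2-yl]prop-2-enoate; 17 1-bromo-3-(triethylsilyloxy)butan-2-one
Product: 20 2-(trimethylsilyl)ethyl (E)-3-{4-[2-oxo-3-(triethylsilyloxy)butylidene]-5-(trifluoromethylsulfonyloxy)-4H-pyran-2-yl}prop-2-enoate, via thiopyrylium bromide 18 (not isolated), via thiirane 19 (not isolated)
Conditions: MeCN, rt; then Et3N, PPh3, 0 °C to rt
Reagents that add atoms: none
Why: Eschenmoser sulfide contraction: the soft thione sulfur is alkylated by the α-bromoketone, Et3N deprotonates the S–CH2–C=O carbon, the ylide closes onto the pyrylium C4 to thiirane 19 and PPh3 removes sulfur, forming the C4a=C5 bond regiospecifically at the former thiocarbonyl carbon.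

Step 8
Reactants: 20 2-(trimethylsilyl)ethyl (E)-3-{4-[2-oxo-3-(triethylsilyloxy)butylidene]-5-(trifluoromethylsulfonyloxy)-4H-pyran-2-yl}prop-2-enoate; 21 carbon monoxide
Product: 22 2-(trimethylsilyl)ethyl (E)-3-{5-formyl-4-[2-oxo-3-(triethylsilyloxy)butylidene]-4H-pyran-2-yl}prop-2-enoate
Conditions: Pd(PPh3)4 (5 mol%), LiCl, CO (1 atm), Bu3SnH (slow addition), THF, 50 °C
Reagents that add atoms: carbon monoxide (21), [C-]#[O+]
Why: Palladium-catalysed reductive carbonylation of an enol triflate (oxidative addition to zerovalent palladium, CO insertion, hydride transfer from Bu3SnH kept at low concentration) introduces C8 as the aldehyde under neutral conditions.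

Step 9
Reactants: 22 2-(trimethylsilyl)ethyl (E)-3-{5-formyl-4-[2-oxo-3-(triethylsilyloxy)butylidene]-4H-pyran-2-yl}prop-2-enoate
Product: 23 2-(trimethylsilyl)ethyl (E)-3-[5-formyl-4-(3-hydroxy-2-oxobutylidene)-4H-pyran-2-yl]prop-2-enoate
Conditions: HF·pyridine, pyridine, THF, 0 °C; used at once
Reagents that add atoms: none
Why: Buffered fluoride cleaves the triethylsilyl ether while the 2-(trimethylsilyl)ethyl ester is inert to HF·pyridine, freeing the acyloin hydroxyl needed for zinc binding.

Step 10
Reactants: 23 2-(trimethylsilyl)ethyl (E)-3-[5-formyl-4-(3-hydroxy-2-oxobutylidene)-4H-pyran-2-yl]prop-2-enoate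
Product: 24 2-(trimethylsilyl)ethyl (E)-3-[(7R,8R)-7,8-dihydroxy-7-methyl-6-oxo-7,8-dihydro-6H-isochromen-3-yl]prop-2-enoate
Conditions: ProPhenol (20 mol%, the antipode that leads to the (7R,8R) diol), Et2Zn (40 mol%), 4 Å molecular sieves, THF, −20 °C; aqueous NH4Cl quench
Reagents that add atoms: none
Why: Proposed new method: the dinuclear zinc complex formed from ProPhenol and Et2Zn is expected to bind the acyloin of 23 as an O6,O7-chelate, remove the C7 hydrogen with its basic zinc alkoxide site and so form a zinc enediolate whose C7 adds to the C8 aldehyde coordinated at the second zinc; the closest known reaction type is the dinuclear-zinc-catalysed direct aldol addition of α-hydroxy ketones to aldehydes, which gives syn-1,2-diols, here extended to an intramolecular case with an α-methyl donor. Ring B closes in the 6-(enolendo)-exo-trig mode, and no other ring size can form because C7 is the only enolisable carbon (C6 is a vinylogous ester through C5=C4a and O2, and C5 and C8a carry no acidic hydrogen). C7 should become R because the planar enediolate, which erases the racemic C7–H centre of 23, is attacked on the face left open by the diarylprolinol pocket of the chosen ligand enantiomer. C8 should become R, cis to the C7 oxygen, because O7 and the aldehyde oxygen are held on the same dizinc core in the bond-forming arrangement. The step needs the catalysed closure to outrun uncatalysed aldolisation, which the weak acidity of the α-position of a vinylogous ester, the absence of free base and the low temperature should secure, and it needs the reactive C4a=C5 isomer, which the push–pull character of that bond supplies by equilibration. The adduct has no hydrogen on C7 or C8a, so it cannot dehydrate and the stereodyad should persist.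

Step 11
Reactants: 25 orsellinic acid (2,4-dihydroxy-6-methylbenzoic acid); 26 tert-butylchlorodimethylsilane
Product: 27 tert-butyldimethylsilyl 2,4-bis(tert-butyldimethylsilyloxy)-6-methylbenzoate
Conditions: imidazole, DMF, rt
Reagents that add atoms: tert-butylchlorodimethylsilane (26), CC(C)(C)[Si](C)(C)Cl
Why: Exhaustive silylation of both phenols and the carboxyl group gives the silyl ester, the direct precursor of the acid chloride, without heating the decarboxylation-prone acid.

Step 12
Reactants: 27 tert-butyldimethylsilyl 2,4-bis(tert-butyldimethylsilyloxy)-6-methylbenzoate; 28 oxalyl chloride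
Product: 29 2,4-bis(tert-butyldimethylsilyloxy)-6-methylbenzoyl chloride
Conditions: DMF (cat.), CH2Cl2, 0 °C to rt
Reagents that add atoms: oxalyl chloride (28), O=C(Cl)C(=O)Cl
Why: The chloroiminium salt from oxalyl chloride and catalytic DMF converts a silyl ester directly into the acid chloride under neutral conditions, so the aryl silyl ethers are kept.

Step 13
Reactants: 24 2-(trimethylsilyl)ethyl (E)-3-[(7R,8R)-7,8-dihydroxy-7-methyl-6-oxo-7,8-dihydro-6H-isochromen-3-yl]prop-2-enoate; 29 2,4-bis(tert-butyldimethylsilyloxy)-6-methylbenzoyl chloride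
Product: 30 (7R,8R)-7-hydroxy-7-methyl-6-oxo-3-{(E)-3-oxo-3-[2-(trimethylsilyl)ethoxy]prop-1-enyl}-7,8-dihydro-6H-isochromen-8-yl 2,4-bis(tert-butyldimethylsilyloxy)-6-methylbenzoate
Conditions: Et3N, DMAP (cat.), CH2Cl2, −20 °C to rt
Reagents that add atoms: none
Why: DMAP-catalysed acylation should take the secondary allylic C8 hydroxyl in preference to the tertiary C7 hydroxyl on steric grounds, the cold, weakly basic conditions are chosen to avoid retro-aldol opening, and C8 keeps its configuration because only the O–H bond reacts.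

Step 14
Reactants: 30 (7R,8R)-7-hydroxy-7-methyl-6-oxo-3-{(E)-3-oxo-3-[2-(trimethylsilyl)ethoxy]prop-1-enyl}-7,8-dihydro-6H-isochromen-8-yl 2,4-bis(tert-butyldimethylsilyloxy)-6-methylbenzoate
Product: 31 target
Conditions: TBAF, AcOH, THF, 0 °C to rt
Reagents that add atoms: none
Why: Fluoride cleaves both aryl silyl ethers and, by β-silyl fragmentation with loss of ethene, the 2-(trimethylsilyl)ethyl ester, while the acetic acid buffer keeps the medium near neutral so that the C8 ester should not migrate to O7 and ring A should not be opened.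

**Compound list**

1 | kojic acid | O=C1C=C(CO)OC=C1O | starting material
2 | N-phenylbis(trifluoromethanesulfonimide) | FC(F)(F)S(=O)(=O)N(c1ccccc1)S(=O)(=O)C(F)(F)F | starting material
3 | 6-(hydroxymethyl)-4-oxo-4H-pyran-3-yl trifluoromethanesulfonate | O=C1C=C(CO)OC=C1OS(=O)(=O)C(F)(F)F | intermediate
4 | 6-formyl-4-oxo-4H-pyran-3-yl trifluoromethanesulfonate | O=CC1=CC(=O)C(OS(=O)(=O)C(F)(F)F)=CO1 | intermediate
5 | (triphenylphosphoranylidene)ketene | O=C=C=P(c1ccccc1)(c1ccccc1)c1ccccc1 | starting material
6 | 2-(trimethylsilyl)ethanol | C[Si](C)(C)CCO | starting material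
7 | 2-(trimethylsilyl)ethyl (triphenylphosphoranylidene)acetate (not isolated) | C[Si](C)(C)CCOC(=O)C=P(c1ccccc1)(c1ccccc1)c1ccccc1 | intermediate
8 | 2-(trimethylsilyl)ethyl (E)-3-[4-oxo-5-(trifluoromethylsulfonyloxy)-4H-pyran-2-yl]prop-2-enoate | C[Si](C)(C)CCOC(=O)/C=C/C1=CC(=O)C(OS(=O)(=O)C(F)(F)F)=CO1 | intermediate
9 | Lawesson's reagent | COc1ccc(cc1)P1(=S)SP(=S)(S1)c1ccc(OC)cc1 | starting material
10 | 2-(trimethylsilyl)ethyl (E)-3-[4-thioxo-5-(trifluoromethylsulfonyloxy)-4H-pyran-2-yl]prop-2-enoate | C[Si](C)(C)CCOC(=O)/C=C/C1=CC(=S)C(OS(=O)(=O)C(F)(F)F)=CO1 | intermediate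
11 | 3-hydroxybutan-2-one (acetoin, racemic) | CC(O)C(C)=O | starting material
12 | chlorotriethylsilane | CC[Si](Cl)(CC)CC | starting material
13 | 3-(triethylsilyloxy)butan-2-one (racemic) | CC[Si](CC)(CC)OC(C)C(C)=O | intermediate
14 | chlorotrimethylsilane | C[Si](C)(C)Cl | starting material
15 | N-bromosuccinimide | BrN1C(=O)CCC1=O | starting material
16 | 3-(triethylsilyloxy)-2-(trimethylsilyloxy)but-1-ene (not isolated) | CC[Si](CC)(CC)OC(C)C(=C)O[Si](C)(C)C | intermediate
17 | 1-bromo-3-(triethylsilyloxy)butan-2-one (racemic) | CC[Si](CC)(CC)OC(C)C(=O)CBr | intermediate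
18 | 4-{[2-oxo-3-(triethylsilyloxy)butyl]sulfanyl}-2-{(E)-3-oxo-3-[2-(trimethylsilyl)ethoxy]prop-1-enyl}-5-(trifluoromethylsulfonyloxy)pyrylium bromide (not isolated) | C[Si](C)(C)CCOC(=O)/C=C/c1cc(SCC(=O)C(C)O[Si](CC)(CC)CC)c(OS(=O)(=O)C(F)(F)F)c[o+]1.[Br-] | intermediate
19 | spiro-thiirane at pyran C4 carrying the 2-(triethylsilyloxy)propanoyl group (not isolated) | C[Si](C)(C)CCOC(=O)/C=C/C1=CC2(SC2C(=O)C(C)O[Si](CC)(CC)CC)C(OS(=O)(=O)C(F)(F)F)=CO1 | intermediate
20 | 2-(trimethylsilyl)ethyl (E)-3-{4-[2-oxo-3-(triethylsilyloxy)butylidene]-5-(trifluoromethylsulfonyloxy)-4H-pyran-2-yl}prop-2-enoate | C[Si](C)(C)CCOC(=O)/C=C/C1=CC(=CC(=O)C(C)O[Si](CC)(CC)CC)C(OS(=O)(=O)C(F)(F)F)=CO1 | intermediate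
21 | carbon monoxide | [C-]#[O+] | starting material
22 | 2-(trimethylsilyl)ethyl (E)-3-{5-formyl-4-[2-oxo-3-(triethylsilyloxy)butylidene]-4H-pyran-2-yl}prop-2-enoate | C[Si](C)(C)CCOC(=O)/C=C/C1=CC(=CC(=O)C(C)O[Si](CC)(CC)CC)C(C=O)=CO1 | intermediate
23 | 2-(trimethylsilyl)ethyl (E)-3-[5-formyl-4-(3-hydroxy-2-oxobutylidene)-4H-pyran-2-yl]prop-2-enoate | C[Si](C)(C)CCOC(=O)/C=C/C1=CC(=CC(=O)C(C)O)C(C=O)=CO1 | intermediate
24 | 2-(trimethylsilyl)ethyl (E)-3-[(7R,8R)-7,8-dihydroxy-7-methyl-6-oxo-7,8-dihydro-6H-isochromen-3-yl]prop-2-enoate | O[C@@H]1C2=COC(/C=C/C(=O)OCC[Si](C)(C)C)=CC2=CC(=O)[C@]1(C)O | intermediate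
25 | orsellinic acid | Cc1cc(O)cc(O)c1C(=O)O | starting material
26 | tert-butylchlorodimethylsilane | CC(C)(C)[Si](C)(C)Cl | starting material
27 | tert-butyldimethylsilyl 2,4-bis(tert-butyldimethylsilyloxy)-6-methylbenzoate | Cc1cc(O[Si](C)(C)C(C)(C)C)cc(O[Si](C)(C)C(C)(C)C)c1C(=O)O[Si](C)(C)C(C)(C)C | intermediate
28 | oxalyl chloride | O=C(Cl)C(=O)Cl | starting material
29 | 2,4-bis(tert-butyldimethylsilyloxy)-6-methylbenzoyl chloride | Cc1cc(O[Si](C)(C)C(C)(C)C)cc(O[Si](C)(C)C(C)(C)C)c1C(=O)Cl | intermediate
30 | (7R,8R)-7-hydroxy-7-methyl-6-oxo-3-{(E)-3-oxo-3-[2-(trimethylsilyl)ethoxy]prop-1-enyl}-7,8-dihydro-6H-isochromen-8-yl 2,4-bis(tert-butyldimethylsilyloxy)-6-methylbenzoate | Cc1cc(O[Si](C)(C)C(C)(C)C)cc(O[Si](C)(C)C(C)(C)C)c1C(=O)O[C@@H]1C2=COC(/C=C/C(=O)OCC[Si](C)(C)C)=CC2=CC(=O)[C@]1(C)O | intermediate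
31 | target | Cc1cc(O)cc(O)c1C(=O)O[C@@H]1C2=COC(/C=C/C(=O)O)=CC2=CC(=O)[C@]1(C)O | target

**Step count and risks**

Total step count: 14. Longest linear sequence: 10 steps (steps 1, 2, 3, 4, 7, 8, 9, 10, 13, 14).

Steps most likely to fail:

1. Step 10 (proposed new method). The process at risk is loss of catalyst control: enolisation at C7 may be too slow at the zinc centre, or ring closure may already occur without the catalyst during or after desilylation, giving racemic or trans material. The fallback uses known chemistry and moves stereocontrol from catalysis to resolution. It sets out from 23, which is closed without a chiral catalyst (DBU, 10 mol%, CH2Cl2, 0 °C; base-catalysed intramolecular aldol addition) to the racemic cis-diol F1, separated from any trans isomer by chromatography. Acylative kinetic resolution of the secondary allylic alcohol follows (isobutyric anhydride, 0.55 equiv, chiral isothiourea catalyst benzotetramisole, 5 mol%, iPr2NEt, CHCl3, 0 °C, catalyst antipode chosen so that the (7S,8S) enantiomer reacts). The unwanted enantiomer leaves as the (7S,8S) isobutyrate F2, and the unreacted (7R,8R) alcohol is 24, where the route is rejoined before step 13.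

2. Step 7. The process at risk is attack of base or bromide at the unsubstituted α-position of the S-alkylpyrylium salt with ring opening, or failure of the ylide to close to the thiirane. The fallback avoids the pyrylium salt and base altogether. It sets out from 17, which is converted with N,N'-ditosylhydrazine and DBU (THF, 0 °C) into 1-diazo-3-(triethylsilyloxy)butan-2-one F3. F3 and thione 10 with Rh2(OAc)4 (1 mol%) in toluene should give a thiocarbonyl ylide that closes to thiirane 19, and PPh3 in the same flask removes sulfur (Barton–Kellogg-type olefination). The route is rejoined at 20.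

3. Step 8. The process at risk is reduction instead of carbonylation: direct hydride transfer to the vinylpalladium species (loss of the triflate without CO uptake) or conjugate reduction of the enone and acrylate by palladium hydride. The fallback delivers C8 by cross-coupling at the alcohol level and oxidises afterwards. It sets out from 20, which is coupled with tributyl(hydroxymethyl)stannane (Stille coupling; Pd(PPh3)4, LiCl, dioxane, 80 °C) to 2-(trimethylsilyl)ethyl (E)-3-{5-(hydroxymethyl)-4-[2-oxo-3-(triethylsilyloxy)butylidene]-4H-pyran-2-yl}prop-2-enoate F4. Oxidation of this allylic-type alcohol with MnO2 (CH2Cl2, rt) gives 22, where the route is rejoined before step 9.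

**Further compounds**

F1 | step 10 | racemic cis-diol (1:1 mixture of 24 and its (7S,8S) enantiomer) | O[C@@H]1C2=COC(/C=C/C(=O)OCC[Si](C)(C)C)=CC2=CC(=O)[C@]1(C)O.O[C@H]1C2=COC(/C=C/C(=O)OCC[Si](C)(C)C)=CC2=CC(=O)[C@@]1(C)O
F2 | step 10 | 2-(trimethylsilyl)ethyl (E)-3-[(7S,8S)-7-hydroxy-7-methyl-8-(2-methylpropanoyloxy)-6-oxo-7,8-dihydro-6H-isochromen-3-yl]prop-2-enoate | CC(C)C(=O)O[C@H]1C2=COC(/C=C/C(=O)OCC[Si](C)(C)C)=CC2=CC(=O)[C@@]1(C)O
F3 | step 7 | 1-diazo-3-(triethylsilyloxy)butan-2-one | CC[Si](CC)(CC)OC(C)C(=O)C=[N+]=[N-]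
F4 | step 8 | 2-(trimethylsilyl)ethyl (E)-3-{5-(hydroxymethyl)-4-[2-oxo-3-(triethylsilyloxy)butylidene]-4H-pyran-2-yl}prop-2-enoate | C[Si](C)(C)CCOC(=O)/C=C/C1=CC(=CC(=O)C(C)O[Si](CC)(CC)CC)C(CO)=CO1
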